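**Plan**

- Retrosynthetic cuts, in order: the six O–benzyl bonds; the C3(flavone)–C8(flavan) bond (Negishi coupling); the flavan C3–C4 bond; then N=C (aza-Wittig) and O1–C2 (Mitsunobu) of a seven-membered precursor.
- The flavan C3–C4 bond is made by excising the nitrogen from a 2,3,4,5-tetrahydro-1,4-benzoxazepine (O1–C2–C3–N4–C5), so that C3 and C5 join and the seven-membered ring contracts to the dihydropyran ring.
- Enabling feature: flavan C3–C4 is a bare CH2–CH2 link, C4 is benzylic to the phloroglucinol-type ring, and the stereocentre C2 sits one bond away. An NH placed between the two CH2 groups is a cyclic secondary benzylic amine, and C2 never becomes a reactive centre.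
- Forward order: iodosalicylaldehyde + (S)-azido alcohol → aryl ether → seven-membered ring → nitrogen deletion to the 8-iodoflavan → coupling with an apigenin-derived 3-iodoflavone → hydrogenolysis.
- Stereochemistry: C2 comes from a CBS reduction ((S)-carbinol), is inverted once in the Mitsunobu etherification, and is a spectator afterwards. The C8 (not C6) linkage is fixed by iodinating ortho to the phenol oxygen that becomes O1.

Key step: step 7

Assumption: the target structure fixes only C2 of the flavan, as (S); the hindered C3–C8 axis is unspecified, so its rotamers are taken to equilibrate or, failing that, to be separated after the last step.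

**Step 1**
Reactants: 1 2,4,6-trihydroxybenzaldehyde
Product: 2 2,4-bis(benzyloxy)-6-hydroxybenzaldehyde
Conditions: BnBr (2.05 equiv), K2CO3, DMF, 0 °C → rt
Reagents that add atoms: benzyl bromide, BrCc1ccccc1
Why: Williamson etherification should stop after the 4-OH and one of the two equivalent ortho OH groups, because the remaining ortho OH is hydrogen-bonded to the formyl group and is the least nucleophilic.

**Step 2**
Reactants: 2 2,4-bis(benzyloxy)-6-hydroxybenzaldehyde
Product: 3 4,6-bis(benzyloxy)-2-hydroxy-3-iodobenzaldehyde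
Conditions: NIS (1.05 equiv), TFA (10 mol %), MeCN, 0 °C
Reagents that add atoms: N-iodosuccinimide, O=C1CCC(=O)N1I
Why: Electrophilic aromatic iodination should prefer the position between OH and OBn, which is ortho to the free phenol and less shielded than the position between two OBn groups; an NOE check (the remaining ring proton should contact both OCH2 groups) is planned here, since this iodine defines the later C8 linkage.

**Step 3**
Reactants: 4 1-[4-(benzyloxy)phenyl]-2-bromoethan-1-one
Product: 5 (1S)-1-[4-(benzyloxy)phenyl]-2-bromoethan-1-ol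
Conditions: (S)-2-methyl-CBS-oxazaborolidine (10 mol %), BH3·SMe2, THF, 0 °C, slow addition of 4
Reagents that add atoms: none
Why: CBS reduction with aryl as the large group should deliver hydride in the facial sense that turns acetophenone into (R)-1-phenylethanol, which is the (S)-bromohydrin here because CH2Br outranks aryl.

**Step 4**
Reactants: 5 (1S)-1-[4-(benzyloxy)phenyl]-2-bromoethan-1-ol
Product: 6 (1S)-2-azido-1-[4-(benzyloxy)phenyl]ethan-1-ol
Conditions: NaN3, DMF, 50 °C
Reagents that add atoms: sodium azide, [Na+].[N-]=[N+]=[N-]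
Why: SN2 displacement of the primary bromide by azide should leave the carbinol stereocentre untouched.

**Step 5**
Reactants: 3 4,6-bis(benzyloxy)-2-hydroxy-3-iodobenzaldehyde; 6 (1S)-2-azido-1-[4-(benzyloxy)phenyl]ethan-1-ol
Product: 7 2-{(1R)-2-azido-1-[4-(benzyloxy)phenyl]ethoxy}-4,6-bis(benzyloxy)-3-iodobenzaldehyde
Conditions: PPh3, DIAD, THF, 0 °C (betaine preformed), then 6 and 3, 0 °C → rt
Reagents that add atoms: none
Why: Mitsunobu etherification, in which the acidic phenol of 3 should displace the oxyphosphonium ion of 6 by SN2 with inversion ((S)-carbinol to (R)-aryl ether), while the preformed betaine keeps free PPh3 away from the azide and the β-azido group disfavours ionisation of the p-alkoxybenzylic centre.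

**Step 6**
Reactants: 7 2-{(1R)-2-azido-1-[4-(benzyloxy)phenyl]ethoxy}-4,6-bis(benzyloxy)-3-iodobenzaldehyde
Product: 10 (2R)-6,8-bis(benzyloxy)-2-[4-(benzyloxy)phenyl]-9-iodo-2,3,4,5-tetrahydro-1,4-benzoxazepine, via iminophosphorane 8 (not isolated), via cyclic imine 9 (not isolated)
Conditions: PPh3, toluene, rt → 60 °C; then NaBH4, MeOH, 0 °C
Reagents that add atoms: none
Why: Staudinger reaction of the azide followed by intramolecular aza-Wittig condensation with the ortho aldehyde should close the seven-membered cyclic imine, and NaBH4 should reduce its C=N bond without touching the stereocentre.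

**Step 7**
Reactants: 10 (2R)-6,8-bis(benzyloxy)-2-[4-(benzyloxy)phenyl]-9-iodo-2,3,4,5-tetrahydro-1,4-benzoxazepine
Product: 13 (2S)-5,7-bis(benzyloxy)-2-[4-(benzyloxy)phenyl]-8-iodo-3,4-dihydro-2H-chromene, via N-amino adduct 11 (not isolated), via isodiazene 12 (not isolated)
Conditions: N-(benzyloxy)-N-(pivaloyloxy)-4-(trifluoromethyl)benzamide (1.5 equiv), THF, 45 °C
Reagents that add atoms: none
Why: The secondary amine should attack the electrophilic nitrogen of the anomeric amide with loss of pivalate to give adduct 11, which expels benzyl 4-(trifluoromethyl)benzoate to form isodiazene 12; this loses N2 to a tethered singlet 1,6-diradical (a benzylic radical at the future C4, stabilised by the trioxygenated ring, and a primary radical at C3) that collapses to the C3–C4 bond. The closest known reaction type is the nitrogen deletion of secondary benzylic amines with anomeric amides, including the contraction of benzo-fused cyclic amines by one ring atom. The seven-membered ring contracts to the six-membered dihydropyran ring by intramolecular radical–radical recombination, not by a polar cyclisation. No stereocentre is formed: C2 is not a radical site and keeps its four bonds, and its descriptor changes from R to S only because CH2N outranks aryl whereas CH2C does not. The selectivity needed is recombination over β-scission of the C2–O bond (which would give an ortho-quinone methide and 4-benzyloxystyrene and, on their recombination, racemic material) and over hydrogen-atom disproportionation; the short tether, the solvent cage and the mild temperature should secure it. The aryl iodide and the benzyl ethers should be inert, the amine being the only nucleophile present.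

**Step 8**
Reactants: 14 apigenin (5,7-dihydroxy-2-(4-hydroxyphenyl)-4H-chromen-4-one)
Product: 15 5,7-bis(benzyloxy)-2-[4-(benzyloxy)phenyl]-4H-chromen-4-one
Conditions: BnBr (3.6 equiv), K2CO3, DMF, 80 °C
Reagents that add atoms: benzyl bromide, BrCc1ccccc1
Why: Williamson etherification of all three phenols, with heating needed to alkylate the 5-OH that is hydrogen-bonded to the C4 carbonyl.

**Step 9**
Reactants: 15 5,7-bis(benzyloxy)-2-[4-(benzyloxy)phenyl]-4H-chromen-4-one
Product: 17 5,7-bis(benzyloxy)-2-[4-(benzyloxy)phenyl]-3-iodo-4H-chromen-4-one, via 3-lithioflavone 16 (not isolated)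
Conditions: LDA (1.2 equiv), THF, −78 °C; then I2, −78 → −40 °C
Reagents that add atoms: iodine, II
Why: Deprotonation of the flavone at C3 by LDA and iodine quench of the vinyllithium should place the halogen at C3 only, avoiding the ring A positions that electrophilic iodination would attack, with the low temperature suppressing ring opening of the 3-lithio species.

**Step 10**
Reactants: 13 (2S)-5,7-bis(benzyloxy)-2-[4-(benzyloxy)phenyl]-8-iodo-3,4-dihydro-2H-chromene; 17 5,7-bis(benzyloxy)-2-[4-(benzyloxy)phenyl]-3-iodo-4H-chromen-4-one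
Product: 20 5,7-bis(benzyloxy)-2-[4-(benzyloxy)phenyl]-3-{(2S)-5,7-bis(benzyloxy)-2-[4-(benzyloxy)phenyl]-3,4-dihydro-2H-chromen-8-yl}-4H-chromen-4-one, via arylmagnesium chloride 18 (not isolated), via arylzinc chloride 19 (not isolated)
Conditions: 13, iPrMgCl·LiCl, THF, −20 °C; ZnCl2, −20 °C → rt; then 17 (1.2 equiv), Pd(OAc)2 (5 mol %), SPhos (10 mol %), THF/NMP, 65 °C
Reagents that add atoms: none
Why: Iodine–magnesium exchange assisted by the two ortho oxygens, transmetalation to zinc and Negishi coupling with the 3-iodoflavone (zerovalent palladium formed in situ, bulky biarylphosphine for a doubly ortho-substituted pair) should form the C3–C8 bond without the base-induced protodemetalation that 2,6-dialkoxyaryl boron reagents suffer, and without touching C2.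

**Step 11**
Reactants: 20 hexa-O-benzyl daphnodorin D2 (full name as in step 10)
Product: 21 daphnodorin D2
Conditions: H2 (1 atm), Pd(OH)2/C, THF/MeOH, rt, stopped at the calculated H2 uptake
Reagents that add atoms: none
Why: Hydrogenolysis of the six benzyl ethers under neutral conditions should spare the tetrasubstituted C2=C3 bond of the flavone and the cyclic benzylic C2–O bond of the flavan, so the (2S) centre is kept.

**Compound list**

1 | 2,4,6-trihydroxybenzaldehyde | O=Cc1c(O)cc(O)cc1O | starting material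
2 | 2,4-bis(benzyloxy)-6-hydroxybenzaldehyde | O=Cc1c(O)cc(OCc2ccccc2)cc1OCc1ccccc1 | intermediate
3 | 4,6-bis(benzyloxy)-2-hydroxy-3-iodobenzaldehyde | O=Cc1c(O)c(I)c(OCc2ccccc2)cc1OCc1ccccc1 | intermediate
4 | 1-[4-(benzyloxy)phenyl]-2-bromoethan-1-one | O=C(CBr)c1ccc(OCc2ccccc2)cc1 | starting material
5 | (1S)-1-[4-(benzyloxy)phenyl]-2-bromoethan-1-ol | O[C@H](CBr)c1ccc(OCc2ccccc2)cc1 | intermediate
6 | (1S)-2-azido-1-[4-(benzyloxy)phenyl]ethan-1-ol | O[C@H](CN=[N+]=[N-])c1ccc(OCc2ccccc2)cc1 | intermediate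
7 | 2-{(1R)-2-azido-1-[4-(benzyloxy)phenyl]ethoxy}-4,6-bis(benzyloxy)-3-iodobenzaldehyde | O=Cc1c(O[C@@H](CN=[N+]=[N-])c2ccc(OCc3ccccc3)cc2)c(I)c(OCc2ccccc2)cc1OCc1ccccc1 | intermediate
8 | iminophosphorane of 7: 4,6-bis(benzyloxy)-2-{(1R)-1-[4-(benzyloxy)phenyl]-2-[(triphenylphosphoranylidene)amino]ethoxy}-3-iodobenzaldehyde | O=Cc1c(O[C@@H](CN=P(c2ccccc2)(c2ccccc2)c2ccccc2)c2ccc(OCc3ccccc3)cc2)c(I)c(OCc2ccccc2)cc1OCc1ccccc1 | intermediate
9 | cyclic imine: (2R)-6,8-bis(benzyloxy)-2-[4-(benzyloxy)phenyl]-9-iodo-2,3-dihydro-1,4-benzoxazepine | Ic1c(OCc3ccccc3)cc(OCc3ccccc3)c2c1O[C@H](c1ccc(OCc3ccccc3)cc1)CN=C2 | intermediate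
10 | (2R)-6,8-bis(benzyloxy)-2-[4-(benzyloxy)phenyl]-9-iodo-2,3,4,5-tetrahydro-1,4-benzoxazepine | Ic1c(OCc3ccccc3)cc(OCc3ccccc3)c2c1O[C@H](c1ccc(OCc3ccccc3)cc1)CNC2 | intermediate
11 | N-amino adduct: N-(benzyloxy)-N-{(2R)-6,8-bis(benzyloxy)-2-[4-(benzyloxy)phenyl]-9-iodo-2,3-dihydro-1,4-benzoxazepin-4(5H)-yl}-4-(trifluoromethyl)benzamide | Ic1c(OCc3ccccc3)cc(OCc3ccccc3)c2c1O[C@H](c1ccc(OCc3ccccc3)cc1)CN(N(OCc1ccccc1)C(=O)c1ccc(C(F)(F)F)cc1)C2 | intermediate
12 | isodiazene (1,1-diazene) on N4 of the benzoxazepine ring of 10 | Ic1c(OCc3ccccc3)cc(OCc3ccccc3)c2c1O[C@H](c1ccc(OCc3ccccc3)cc1)C[N+](=[N-])C2 | intermediate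
13 | (2S)-5,7-bis(benzyloxy)-2-[4-(benzyloxy)phenyl]-8-iodo-3,4-dihydro-2H-chromene | Ic1c(OCc3ccccc3)cc(OCc3ccccc3)c2c1O[C@H](c1ccc(OCc3ccccc3)cc1)CC2 | intermediate
14 | apigenin | O=c1cc(-c2ccc(O)cc2)oc2cc(O)cc(O)c12 | starting material
15 | 5,7-bis(benzyloxy)-2-[4-(benzyloxy)phenyl]-4H-chromen-4-one | O=c1cc(-c2ccc(OCc3ccccc3)cc2)oc2cc(OCc3ccccc3)cc(OCc3ccccc3)c12 | intermediate
16 | 3-lithio derivative of 15 | O=c1c([Li])c(-c2ccc(OCc3ccccc3)cc2)oc2cc(OCc3ccccc3)cc(OCc3ccccc3)c12 | intermediate
17 | 5,7-bis(benzyloxy)-2-[4-(benzyloxy)phenyl]-3-iodo-4H-chromen-4-one | O=c1c(I)c(-c2ccc(OCc3ccccc3)cc2)oc2cc(OCc3ccccc3)cc(OCc3ccccc3)c12 | intermediate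
18 | {(2S)-5,7-bis(benzyloxy)-2-[4-(benzyloxy)phenyl]-3,4-dihydro-2H-chromen-8-yl}magnesium chloride | Cl[Mg]c1c(OCc3ccccc3)cc(OCc3ccccc3)c2c1O[C@H](c1ccc(OCc3ccccc3)cc1)CC2 | intermediate
19 | {(2S)-5,7-bis(benzyloxy)-2-[4-(benzyloxy)phenyl]-3,4-dihydro-2H-chromen-8-yl}zinc chloride | Cl[Zn]c1c(OCc3ccccc3)cc(OCc3ccccc3)c2c1O[C@H](c1ccc(OCc3ccccc3)cc1)CC2 | intermediate
20 | 5,7-bis(benzyloxy)-2-[4-(benzyloxy)phenyl]-3-{(2S)-5,7-bis(benzyloxy)-2-[4-(benzyloxy)phenyl]-3,4-dihydro-2H-chromen-8-yl}-4H-chromen-4-one | O=c1c(-c2c(OCc3ccccc3)cc(OCc3ccccc3)c3c2O[C@H](c2ccc(OCc4ccccc4)cc2)CC3)c(-c2ccc(OCc3ccccc3)cc2)oc2cc(OCc3ccccc3)cc(OCc3ccccc3)c12 | intermediate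
21 | daphnodorin D2 | O=c1c(-c2c(O)cc(O)c3c2O[C@H](c2ccc(O)cc2)CC3)c(-c2ccc(O)cc2)oc2cc(O)cc(O)c12 | target

**Count**

Total steps: 11. Longest linear sequence: 7 steps (1, 2, 5, 6, 7, 10, 11; the branch 3, 4, 5, 6, 7, 10, 11 is equally long).

**Steps most likely to fail**

Step 7 (nitrogen deletion). The diradical may undergo β-scission of the C2–O bond before it recombines, which would fragment the ring and erode the configuration at C2, or it may disproportionate. The fallback builds the flavan without nitrogen, setting out from 3 and returning at 13. Claisen–Schmidt condensation of 3 with commercial 1-[4-(benzyloxy)phenyl]ethan-1-one (KOH, EtOH) should give the chalcone (2E)-3-[4,6-bis(benzyloxy)-2-hydroxy-3-iodophenyl]-1-[4-(benzyloxy)phenyl]prop-2-en-1-one F1. Conjugate reduction with [(Ph3P)CuH]6 in toluene, which spares the aryl iodide and the benzyl ethers, should give the dihydrochalcone 3-[4,6-bis(benzyloxy)-2-hydroxy-3-iodophenyl]-1-[4-(benzyloxy)phenyl]propan-1-one F2. CBS reduction with (S)-2-methyl-CBS-oxazaborolidine and excess BH3·SMe2 should give the carbinol (1R)-3-[4,6-bis(benzyloxy)-2-hydroxy-3-iodophenyl]-1-[4-(benzyloxy)phenyl]propan-1-ol F3. Intramolecular Mitsunobu etherification (PPh3, DIAD, THF) with inversion should then close the six-membered ring directly to 13.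

Step 10 (Negishi coupling). Transmetalation and reductive elimination at a bond flanked by four ortho substituents may be slower than protodemetalation and homocoupling. The fallback replaces the sp2–sp2 coupling by an enolate arylation and builds the pyranone ring afterwards, setting out from 13 and returning at 20. Palladium-catalysed α-arylation of commercial 1-[2,4-bis(benzyloxy)-6-hydroxyphenyl]ethan-1-one, used as its phenoxide–enolate dianion (NaOtBu 2.2 equiv, Pd(OAc)2, XPhos, toluene, 80 °C), with iodide 13 should give the deoxybenzoin 1-[2,4-bis(benzyloxy)-6-hydroxyphenyl]-2-{(2S)-5,7-bis(benzyloxy)-2-[4-(benzyloxy)phenyl]-3,4-dihydro-2H-chromen-8-yl}ethan-1-one F4. Aroylation with 4-(benzyloxy)benzoyl chloride (K2CO3, acetone, reflux) with Baker–Venkataraman acyl transfer should give the diketone 1-[2,4-bis(benzyloxy)-6-hydroxyphenyl]-3-[4-(benzyloxy)phenyl]-2-{(2S)-5,7-bis(benzyloxy)-2-[4-(benzyloxy)phenyl]-3,4-dihydro-2H-chromen-8-yl}propane-1,3-dione F5. Cyclodehydration of F5 (catalytic TsOH, toluene) should give 20; the flavan oxygens stay benzylated, so only the ring A phenol can close.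

Step 5 (intermolecular Mitsunobu). Attack by the doubly ortho-substituted, hydrogen-bonded phenol may be slow enough for the oxyphosphonium ion to ionise at the p-alkoxybenzylic carbon, with loss of enantiopurity, or to eliminate. The fallback forms the C–N bond first and closes the C–O bond intramolecularly, setting out from 6 and 3 and returning at 10. Staudinger reduction of 6 (PPh3, THF/H2O) should give the amino alcohol (1S)-2-amino-1-[4-(benzyloxy)phenyl]ethan-1-ol F6. Reductive amination with 3 (MeOH, then NaBH4) should give the amine 3,5-bis(benzyloxy)-2-[({(2S)-2-[4-(benzyloxy)phenyl]-2-hydroxyethyl}amino)methyl]-6-iodophenol F7. N-Sulfonylation with 2-nitrobenzenesulfonyl chloride (NaHCO3, CH2Cl2/H2O) should give the sulfonamide N-{[4,6-bis(benzyloxy)-2-hydroxy-3-iodophenyl]methyl}-N-{(2S)-2-[4-(benzyloxy)phenyl]-2-hydroxyethyl}-2-nitrobenzenesulfonamide F8, which has no carbonyl group to take part at the activated carbinol. Intramolecular Mitsunobu closure (PPh3, DIAD, THF) with inversion should give the ring compound (2R)-6,8-bis(benzyloxy)-2-[4-(benzyloxy)phenyl]-9-iodo-4-(2-nitrobenzenesulfonyl)-2,3,4,5-tetrahydro-1,4-benzoxazepine F9. Removal of the sulfonyl group with PhSH and K2CO3 in DMF should give 10.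

**Further compounds**

F1 | step 7 | (2E)-3-[4,6-bis(benzyloxy)-2-hydroxy-3-iodophenyl]-1-[4-(benzyloxy)phenyl]prop-2-en-1-one | O=C(/C=C/c1c(O)c(I)c(OCc2ccccc2)cc1OCc1ccccc1)c1ccc(OCc2ccccc2)cc1
F2 | step 7 | 3-[4,6-bis(benzyloxy)-2-hydroxy-3-iodophenyl]-1-[4-(benzyloxy)phenyl]propan-1-one | O=C(CCc1c(O)c(I)c(OCc2ccccc2)cc1OCc1ccccc1)c1ccc(OCc2ccccc2)cc1
F3 | step 7 | (1R)-3-[4,6-bis(benzyloxy)-2-hydroxy-3-iodophenyl]-1-[4-(benzyloxy)phenyl]propan-1-ol | O[C@H](CCc1c(O)c(I)c(OCc2ccccc2)cc1OCc1ccccc1)c1ccc(OCc2ccccc2)cc1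
F4 | step 10 | 1-[2,4-bis(benzyloxy)-6-hydroxyphenyl]-2-{(2S)-5,7-bis(benzyloxy)-2-[4-(benzyloxy)phenyl]-3,4-dihydro-2H-chromen-8-yl}ethan-1-one | O=C(Cc1c(OCc2ccccc2)cc(OCc2ccccc2)c2c1O[C@H](c1ccc(OCc3ccccc3)cc1)CC2)c1c(O)cc(OCc2ccccc2)cc1OCc1ccccc1
F5 | step 10 | 1-[2,4-bis(benzyloxy)-6-hydroxyphenyl]-3-[4-(benzyloxy)phenyl]-2-{(2S)-5,7-bis(benzyloxy)-2-[4-(benzyloxy)phenyl]-3,4-dihydro-2H-chromen-8-yl}propane-1,3-dione | O=C(c1ccc(OCc2ccccc2)cc1)C(c1c(OCc2ccccc2)cc(OCc2ccccc2)c2c1O[C@H](c1ccc(OCc3ccccc3)cc1)CC2)C(=O)c1c(O)cc(OCc2ccccc2)cc1OCc1ccccc1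
F6 | step 5 | (1S)-2-amino-1-[4-(benzyloxy)phenyl]ethan-1-ol | O[C@H](CN)c1ccc(OCc2ccccc2)cc1
F7 | step 5 | 3,5-bis(benzyloxy)-2-[({(2S)-2-[4-(benzyloxy)phenyl]-2-hydroxyethyl}amino)methyl]-6-iodophenol | O[C@H](CNCc1c(O)c(I)c(OCc2ccccc2)cc1OCc1ccccc1)c1ccc(OCc2ccccc2)cc1
F8 | step 5 | N-{[4,6-bis(benzyloxy)-2-hydroxy-3-iodophenyl]methyl}-N-{(2S)-2-[4-(benzyloxy)phenyl]-2-hydroxyethyl}-2-nitrobenzenesulfonamide | O[C@H](CN(Cc1c(O)c(I)c(OCc2ccccc2)cc1OCc1ccccc1)S(=O)(=O)c1ccccc1[N+](=O)[O-])c1ccc(OCc2ccccc2)cc1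
F9 | step 5 | (2R)-6,8-bis(benzyloxy)-2-[4-(benzyloxy)phenyl]-9-iodo-4-(2-nitrobenzenesulfonyl)-2,3,4,5-tetrahydro-1,4-benzoxazepine | Ic1c(OCc3ccccc3)cc(OCc3ccccc3)c2c1O[C@H](c1ccc(OCc3ccccc3)cc1)CN(S(=O)(=O)c1ccccc1[N+](=O)[O-])C2
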